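## Retrosynthetic overview

- The two free phenols (O5–H and O7–H) are unmasked last from a 5,7-bis(triisopropylsilyl) ether. Rings A and B are bought as phloroglucinol and 4-methoxyphenol, and the pyranone (ring C) is the only ring that is built.
- Ring C is cut at C4–C4a, giving a 3,3-bis(aryloxy)acrylic acid whose acyl carbon is held on ring A through O1–C2=C3. The feature used: C8 of ring A carries the prenyl group, so C4a is the single unsubstituted carbon ortho to O1, and it is also ortho to O5 and para to O7.
- The acid comes from allyl 3,3-dichloroacrylate. The two chlorides at C2 are replaced in turn, first by the ring A phenol (O1–C2), then by 4-methoxyphenol. The allyl ester is removed with zerovalent palladium and formate, because the strong acid that a tert-butyl ester needs would protonate C3 of the ketene acetal and the prenyl alkene.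
- The ring A phenol comes from phloroglucinol by C-prenylation and twofold silylation, which leaves free one of the two hydroxyls next to the prenyl group.

Key step: step 7

Assumption: compounds 7 and 9 to 11 are drawn as the geometrical isomer with the ring A oxygen cis to the carboxyl carbon. The vinylic substitutions may give mixtures of isomers, which would be carried on together because the C2–C3 bond turns freely in ion 12. (Prenyl = 3-methylbut-2-en-1-yl.)

## Route

Step 1
Reactants: 1 phloroglucinol; 2 prenyl bromide
Product: 3 2-prenylphloroglucinol (2-(3-methylbut-2-en-1-yl)benzene-1,3,5-triol)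
Conditions: 1 (3 equiv), KOH (1.1 equiv), H2O, 0 °C; 2 (1 equiv) dropwise, 0 °C → rt
Reagents that add atoms: none
Why: Phenolate C-alkylation: in water the oxygen atoms of the phloroglucinolate are tied up by hydrogen bonding, so the soft primary allylic bromide should be taken up at ring carbon (SN2), and the excess of 1 holds back a second prenylation.

Step 2
Reactants: 3 2-prenylphloroglucinol
Product: 4 2-prenyl-3,5-bis(triisopropylsilyloxy)phenol
Conditions: iPr3SiCl (2.05 equiv), imidazole (4 equiv), DMF, 0 °C
Reagents that add atoms: triisopropylsilyl chloride, CC(C)[Si](Cl)(C(C)C)C(C)C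
Why: Silyl ether formation under steric control: the bulky chlorosilane should take the hydroxyl para to the prenyl group first and one of the two equivalent flanking hydroxyls second, while the last hydroxyl, crowded by the prenyl chain that the new neighbour pushes towards it, reacts most slowly, so that two equivalents should stop at 4.

Step 3
Reactants: 5 3,3-dichloroacrylic acid
Product: 6 allyl 3,3-dichloroacrylate
Conditions: allyl bromide (1.2 equiv), KHCO3 (1.2 equiv), DMF, rt
Reagents that add atoms: allyl bromide, C=CCBr
Why: Carboxylate O-alkylation (SN2) with a base that is too weak to take HCl out of the dichlorovinyl group.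

Step 4
Reactants: 4 2-prenyl-3,5-bis(triisopropylsilyloxy)phenol; 6 allyl 3,3-dichloroacrylate
Product: 7 allyl (E)-3-chloro-3-[2-prenyl-3,5-bis(triisopropylsilyloxy)phenoxy]acrylate
Conditions: 6 (1.3 equiv), K2CO3 (1.5 equiv, dried), MeCN, 0 °C → rt
Reagents that add atoms: none
Why: Nucleophilic vinylic substitution by addition–elimination at the β-carbon of the acrylate (the same product would arise by HCl loss and conjugate addition), and it should stop after one chloride because the aryloxy group now donates into the acrylate and the phenoxide is hindered.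

Step 5
Reactants: 7 allyl (E)-3-chloro-3-[2-prenyl-3,5-bis(triisopropylsilyloxy)phenoxy]acrylate; 8 4-methoxyphenol
Product: 9 allyl (Z)-3-(4-methoxyphenoxy)-3-[2-prenyl-3,5-bis(triisopropylsilyloxy)phenoxy]acrylate
Conditions: 8 (1.0 equiv), K2CO3 (1.5 equiv, dried), DMF, rt
Reagents that add atoms: none
Why: Second nucleophilic vinylic substitution (addition–elimination): the small and more nucleophilic 4-methoxyphenoxide adds to the β-carbon, and from the resulting enolate chloride leaves far more readily than either aryloxide, so that one equivalent of 8 should give the mixed ketene acetal without exchange of the ring A aryloxy group.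

Step 6
Reactants: 9 allyl (Z)-3-(4-methoxyphenoxy)-3-[2-prenyl-3,5-bis(triisopropylsilyloxy)phenoxy]acrylate
Product: 10 (Z)-3-(4-methoxyphenoxy)-3-[2-prenyl-3,5-bis(triisopropylsilyloxy)phenoxy]acrylic acid (used crude and cold)
Conditions: Pd(PPh3)4 (5 mol %), HCO2H (2 equiv), Et3N (2.5 equiv), THF, rt; cold pH 5 buffer work-up
Reagents that add atoms: none
Why: Tsuji–Trost-type deallylation: zerovalent palladium ionises the allyl ester to a π-allyl complex that formate reduces to propene, and the nearly neutral medium holds no hydroxide, nucleophilic amine, fluoride or strong acid, so the ketene acetal carbon, the aryl silyl ethers and the prenyl group should all be left alone.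

Step 7
Reactants: 10 (Z)-3-(4-methoxyphenoxy)-3-[2-prenyl-3,5-bis(triisopropylsilyloxy)phenoxy]acrylic acid
Product: 13 2-(4-methoxyphenoxy)-8-prenyl-5,7-bis(triisopropylsilyloxy)chromen-4-one, via mixed trifluoroacetic anhydride 11 (not isolated), via acylium trifluoroacetate 12 (not isolated)
Conditions: (CF3CO)2O (1.2 equiv), 2,6-di-tert-butylpyridine (2.5 equiv), CH2Cl2 (0.01 M), −20 °C → rt
Reagents that add atoms: trifluoroacetic anhydride, O=C(OC(=O)C(F)(F)F)C(F)(F)F (its trifluoroacetyl group stands only in 11 and in the counter-ion of 12; no atom of it stays in 13)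
Why: Proposed new method: trifluoroacetic anhydride should turn acid 10 into mixed anhydride 11, which should lose trifluoroacetate easily because the resulting acylium ion 12 is at the same time a ketene-substituted dioxocarbenium ion, O=C=CH–C(+)(OAr)2, in which C2–C3 is a single bond, so both alkene isomers can reach the conformer that places ring A over the acyl carbon. C4a then attacks C4 and the Wheland intermediate gives its proton to the hindered pyridine, which forms the C4–C4a bond and closes ring C in a six-membered closure that is exo to the C–O multiple bond of the acylium ion (6-exo-dig). The closest known reaction type is the Ruhemann-type cyclodehydration of β-aryloxyacrylic acids to chromones, an intramolecular Friedel–Crafts acylation, together with the acylation of activated arenes by acyl trifluoroacetates, but a β,β-bis(aryloxy)acrylic acid has not been used in it. No stereocentre is formed. The step needs ring A to win over ring B and C4a to win over C6: C8 is blocked by the prenyl group, so C4a is the only carbon of ring A within reach and it is ortho to O5 and para to O7, whereas the reachable carbons of ring B are meta to the methoxy group, and C6 is screened from intermolecular acylation or trifluoroacetylation by its two triisopropylsilyloxy neighbours and by the high dilution. The non-nucleophilic pyridine keeps the medium free of trifluoroacetic acid, so that neither C3 of the ketene acetal nor the prenyl alkene should be protonated and the silyl ethers should stay on.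

Step 8
Reactants: 13 2-(4-methoxyphenoxy)-8-prenyl-5,7-bis(triisopropylsilyloxy)chromen-4-one
Product: 14 5,7-dihydroxy-2-(4-methoxyphenoxy)-8-prenylchromen-4-one (target, CNP0274214.0)
Conditions: Bu4NF (2.4 equiv), AcOH (2.6 equiv), THF, 0 °C
Reagents that add atoms: none
Why: Fluoride-driven cleavage of the aryl silyl ethers (strong Si–F bond), with acetic acid protonating the phenoxides as they form so that no basic species attacks C2 of the vinylogous carbonate or expels the 4-methoxyphenoxy group.

## Compound list

1 | phloroglucinol | Oc1cc(O)cc(O)c1 | starting material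
2 | prenyl bromide | CC(C)=CCBr | starting material
3 | 2-prenylphloroglucinol | CC(C)=CCc1c(O)cc(O)cc1O | intermediate
4 | 2-prenyl-3,5-bis(triisopropylsilyloxy)phenol | CC(C)=CCc1c(O)cc(O[Si](C(C)C)(C(C)C)C(C)C)cc1O[Si](C(C)C)(C(C)C)C(C)C | intermediate
5 | 3,3-dichloroacrylic acid | OC(=O)C=C(Cl)Cl | starting material
6 | allyl 3,3-dichloroacrylate | C=CCOC(=O)C=C(Cl)Cl | intermediate
7 | allyl (E)-3-chloro-3-[2-prenyl-3,5-bis(triisopropylsilyloxy)phenoxy]acrylate | C=CCOC(=O)/C=C(/Cl)Oc1cc(O[Si](C(C)C)(C(C)C)C(C)C)cc(O[Si](C(C)C)(C(C)C)C(C)C)c1CC=C(C)C | intermediate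
8 | 4-methoxyphenol | COc1ccc(O)cc1 | starting material
9 | allyl (Z)-3-(4-methoxyphenoxy)-3-[2-prenyl-3,5-bis(triisopropylsilyloxy)phenoxy]acrylate | C=CCOC(=O)/C=C(/Oc1ccc(OC)cc1)Oc1cc(O[Si](C(C)C)(C(C)C)C(C)C)cc(O[Si](C(C)C)(C(C)C)C(C)C)c1CC=C(C)C | intermediate
10 | (Z)-3-(4-methoxyphenoxy)-3-[2-prenyl-3,5-bis(triisopropylsilyloxy)phenoxy]acrylic acid | OC(=O)/C=C(/Oc1ccc(OC)cc1)Oc1cc(O[Si](C(C)C)(C(C)C)C(C)C)cc(O[Si](C(C)C)(C(C)C)C(C)C)c1CC=C(C)C | intermediate
11 | mixed anhydride of 10 with trifluoroacetic acid (not isolated) | FC(F)(F)C(=O)OC(=O)/C=C(/Oc1ccc(OC)cc1)Oc1cc(O[Si](C(C)C)(C(C)C)C(C)C)cc(O[Si](C(C)C)(C(C)C)C(C)C)c1CC=C(C)C | intermediate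
12 | 3,3-bis(aryloxy)acryloylium trifluoroacetate, no fixed C2–C3 geometry (not isolated) | [O+]#CC=C(Oc1ccc(OC)cc1)Oc1cc(O[Si](C(C)C)(C(C)C)C(C)C)cc(O[Si](C(C)C)(C(C)C)C(C)C)c1CC=C(C)C.[O-]C(=O)C(F)(F)F | intermediate
13 | 2-(4-methoxyphenoxy)-8-prenyl-5,7-bis(triisopropylsilyloxy)chromen-4-one | CC(C)[Si](C(C)C)(C(C)C)Oc1cc(O[Si](C(C)C)(C(C)C)C(C)C)c2c(c1CC=C(C)C)oc(Oc1ccc(OC)cc1)cc2=O | intermediate
14 | 5,7-dihydroxy-2-(4-methoxyphenoxy)-8-prenylchromen-4-one | COc1ccc(Oc2cc(=O)c3c(O)cc(O)c(CC=C(C)C)c3o2)cc1 | target

## Step count and risks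

Total step count: 8. Longest linear sequence: 7 (steps 1, 2, 4, 5, 6, 7, 8).

**1. Step 7 (new method).**
- What may go wrong:
  - The closure may be outrun by protonation at C3 with loss of CO2, by collapse of the ketene acetal to an aryl malonate, or by trifluoroacetylation at C3.
  - It may also simply be too slow, since O1 is tied up in the cation and the 5-silyloxy group crowds C4a.
  - Partial loss of the 5-O-silyl group would do no harm, because step 8 removes it anyway.
- Fallback, known reaction types only, sets out from 4 and 8 and comes back at 13. Here the C4–C4a bond is made first and ring C is closed at O1–C2.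
  - Magnesium-mediated ortho-formylation of 4 (Casnati–Skattebøl; MgCl2, Et3N, paraformaldehyde, THF, reflux) can enter only at the one free ortho carbon. It should give 2-hydroxy-3-prenyl-4,6-bis(triisopropylsilyloxy)benzaldehyde F1.
  - Separately, 8 is added to trichloroethylene (K2CO3, DMF, 70 °C) to give (E)-1,2-dichlorovinyl 4-methoxyphenyl ether F2.
  - n-BuLi (2 equiv, THF, −78 °C) takes HCl out of F2 to give chloroethynyl 4-methoxyphenyl ether F3. It then exchanges chlorine for lithium to give lithium (4-methoxyphenoxy)acetylide F4.
  - An excess of F4 (the first equivalent deprotonates the phenol) adds to F1. After an NH4Cl quench this gives the racemic propargylic alcohol 1-[2-hydroxy-3-prenyl-4,6-bis(triisopropylsilyloxy)phenyl]-3-(4-methoxyphenoxy)prop-2-yn-1-ol F5.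
  - MnO2 in CH2Cl2 oxidises F5 to the ynone 1-[2-hydroxy-3-prenyl-4,6-bis(triisopropylsilyloxy)phenyl]-3-(4-methoxyphenoxy)prop-2-yn-1-one F6.
  - The phenol of F6 adds to the aryloxy-bearing alkyne carbon (6-endo-dig oxa-Michael addition, K2CO3, acetone) to give 13.

**2. Step 6.**
- What may go wrong: the deallylation itself is dependable, but on liberation and isolation the free acid may protonate its own C3 and then lose CO2 or hydrolyse.
- Fallback sets out from 9 and comes back at 11. The carboxyl group is carried as a salt and the free acid 10 is left out of the route.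
  - The allyl group is transferred to a carboxylate salt (Pd(PPh3)4, potassium 2-ethylhexanoate, EtOAc/CH2Cl2, rt). This gives potassium (Z)-3-(4-methoxyphenoxy)-3-[2-prenyl-3,5-bis(triisopropylsilyloxy)phenoxy]acrylate F7.
  - The dried salt is suspended in CH2Cl2 with 2,6-di-tert-butylpyridine and treated with (CF3CO)2O. This forms 11 directly, with no acid released at that stage.

**3. Step 2.**
- What may go wrong: the three hydroxyls may be poorly discriminated. That means over-silylation, or silylation of both hydroxyls beside the prenyl group, which leaves the wrong one free.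
- Fallback sets out from 1 and comes back at 4. It also passes by the prenylation of step 1, and a sigmatropic shift fixes the free hydroxyl next to the prenyl group.
  - 1 is silylated twice (iPr3SiCl, imidazole, DMF), where no regioisomer is possible, to give 3,5-bis(triisopropylsilyloxy)phenol F8.
  - 2-Methylbut-3-en-2-ol is converted with n-BuLi and di-tert-butyl dicarbonate into tert-butyl 2-methylbut-3-en-2-yl carbonate F9.
  - Pd(PPh3)4-catalysed O-allylation of F8 with F9 (THF, 0 °C) gives the branched ether 1-(2-methylbut-3-en-2-yloxy)-3,5-bis(triisopropylsilyloxy)benzene F10.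
  - An aromatic Claisen rearrangement of F10 (N,N-diethylaniline, about 130 °C) moves the allyl unit with inversion to one of the two equivalent ortho carbons. This gives 4.

## Further compounds

F1 | step 7 | 2-hydroxy-3-prenyl-4,6-bis(triisopropylsilyloxy)benzaldehyde | O=Cc1c(O)c(CC=C(C)C)c(O[Si](C(C)C)(C(C)C)C(C)C)cc1O[Si](C(C)C)(C(C)C)C(C)C
F2 | step 7 | (E)-1,2-dichlorovinyl 4-methoxyphenyl ether | COc1ccc(O/C(Cl)=C\Cl)cc1
F3 | step 7 | chloroethynyl 4-methoxyphenyl ether | COc1ccc(OC#CCl)cc1
F4 | step 7 | lithium (4-methoxyphenoxy)acetylide | [Li]C#COc1ccc(OC)cc1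
F5 | step 7 | 1-[2-hydroxy-3-prenyl-4,6-bis(triisopropylsilyloxy)phenyl]-3-(4-methoxyphenoxy)prop-2-yn-1-ol (racemic) | OC(C#COc1ccc(OC)cc1)c1c(O)c(CC=C(C)C)c(O[Si](C(C)C)(C(C)C)C(C)C)cc1O[Si](C(C)C)(C(C)C)C(C)C
F6 | step 7 | 1-[2-hydroxy-3-prenyl-4,6-bis(triisopropylsilyloxy)phenyl]-3-(4-methoxyphenoxy)prop-2-yn-1-one | O=C(C#COc1ccc(OC)cc1)c1c(O)c(CC=C(C)C)c(O[Si](C(C)C)(C(C)C)C(C)C)cc1O[Si](C(C)C)(C(C)C)C(C)C
F7 | step 6 | potassium (Z)-3-(4-methoxyphenoxy)-3-[2-prenyl-3,5-bis(triisopropylsilyloxy)phenoxy]acrylate | [K+].[O-]C(=O)/C=C(/Oc1ccc(OC)cc1)Oc1cc(O[Si](C(C)C)(C(C)C)C(C)C)cc(O[Si](C(C)C)(C(C)C)C(C)C)c1CC=C(C)C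
F8 | step 2 | 3,5-bis(triisopropylsilyloxy)phenol | Oc1cc(O[Si](C(C)C)(C(C)C)C(C)C)cc(O[Si](C(C)C)(C(C)C)C(C)C)c1
F9 | step 2 | tert-butyl 2-methylbut-3-en-2-yl carbonate | C=CC(C)(C)OC(=O)OC(C)(C)C
F10 | step 2 | 1-(2-methylbut-3-en-2-yloxy)-3,5-bis(triisopropylsilyloxy)benzene | C=CC(C)(C)Oc1cc(O[Si](C(C)C)(C(C)C)C(C)C)cc(O[Si](C(C)C)(C(C)C)C(C)C)c1
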